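**Retrosynthetic overview**
- The target comes from its 5,7-di-O-methyl ether; O-demethylation is the last step.
- Ring C (the 4-pyranone) comes from acid cyclodehydration of a 1-(2-hydroxyaryl)-3-phenylpropane-1,3-dione. That diketone is made by the key C–C bond formation: an intermolecular Claisen condensation of a 2-hydroxy-4,6-dimethoxy-3-(piperidin-2-yl)acetophenone with methyl benzoate.
- The acetophenone comes from Friedel–Crafts acetylation with selective ortho-demethylation of (R)-1-methyl-2-(2,4,6-trimethoxyphenyl)piperidine. Ring A is bought as 2,4,6-trimethoxybenzaldehyde.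
- The piperidine ring comes from a δ-lactam (N-methylation, reduction), itself from a δ-amino ester made by two-carbon Wittig extension of a β-amino aldehyde.
- The stereocentre is set by an intermolecular Mannich addition of the methyl acetate enolate to the (S)-tert-butanesulfinyl imine of the aldehyde. Ring order: piperidine first, ring C last.

Assumption: the stereocentre in the SMILES is read as (R) at piperidine C2; LiN(i-Pr)2, ClTi(OiPr)3 and i-Bu2AlH are bought as solutions.

**Step 1**
Reactants: 1 2,4,6-trimethoxybenzaldehyde; 2 (S)-2-methylpropane-2-sulfinamide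
Product: 3 (S)-N-[(E)-(2,4,6-trimethoxyphenyl)methylidene]-2-methylpropane-2-sulfinamide
Conditions: Ti(OEt)4 (2 equiv), THF, 65 °C; brine, filter
Reagents that add atoms: none
Why: Sulfinimine condensation; Ti(OEt)4 is both Lewis acid and water scavenger, so even this electron-rich, hindered aldehyde gives the E-imine, and the sulfur stereocentre is untouched.

**Step 2**
Reactants: 3 (S)-N-[(E)-(2,4,6-trimethoxyphenyl)methylidene]-2-methylpropane-2-sulfinamide; 4 methyl acetate
Product: 7 methyl (3R)-3-{[(S)-tert-butylsulfinyl]amino}-3-(2,4,6-trimethoxyphenyl)propanoate, via lithium enolate of methyl acetate 5 (not isolated), via titanium enolate of methyl acetate 6 (not isolated)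
Conditions: 4, LiN(i-Pr)2, THF, −78 °C; ClTi(OiPr)3 (2 equiv per enolate); then 3, −78 °C; aq. NH4Cl
Reagents that add atoms: none
Why: Sulfinimine Mannich reaction through a closed six-membered chair transition state in which titanium bridges the enolate and the sulfinyl oxygen with tert-butyl equatorial, so the (S)-sulfinyl group delivers the enolate to one imine face and sets the (3R) centre (dr normally above 95:5, minor isomer removed by chromatography).

**Step 3**
Reactants: 7 methyl (3R)-3-{[(S)-tert-butylsulfinyl]amino}-3-(2,4,6-trimethoxyphenyl)propanoate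
Product: 8 (3R)-3-{[(S)-tert-butylsulfinyl]amino}-3-(2,4,6-trimethoxyphenyl)propanal
Conditions: i-Bu2AlH (2.2 equiv), CH2Cl2, −78 °C; MeOH, then aq. KNaC4H4O6 (potassium sodium tartrate)
Reagents that add atoms: none
Why: Partial ester reduction; the aluminium hemiacetal, chelated by the deprotonated sulfinamide, survives at −78 °C until work-up, and the stereocentre is not alpha to the carbonyl.

**Step 4**
Reactants: 8 (3R)-3-{[(S)-tert-butylsulfinyl]amino}-3-(2,4,6-trimethoxyphenyl)propanal; 9 ethyl 2-(triphenyl-λ5-phosphanylidene)acetate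
Product: 10 ethyl (2E,5R)-5-{[(S)-tert-butylsulfinyl]amino}-5-(2,4,6-trimethoxyphenyl)pent-2-enoate
Conditions: CH2Cl2, rt, 12 h
Reagents that add atoms: none
Why: Wittig olefination with a stabilised ylide runs under neutral conditions, which avoids beta-elimination of the sulfinamide, and adds the two carbons needed for a six-membered ring; the E/Z ratio is irrelevant because the alkene is hydrogenated next.

**Step 5**
Reactants: 10 ethyl (2E,5R)-5-{[(S)-tert-butylsulfinyl]amino}-5-(2,4,6-trimethoxyphenyl)pent-2-enoate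
Product: 11 ethyl (5R)-5-{[(S)-tert-butylsulfinyl]amino}-5-(2,4,6-trimethoxyphenyl)pentanoate
Conditions: H2 (1 atm), 10% Pd/C, EtOAc, rt
Reagents that add atoms: none
Why: Heterogeneous catalytic hydrogenation of the conjugated alkene; the sulfinamide, aryl ethers and benzylic C–N bond are inert under these mild conditions.

**Step 6**
Reactants: 11 ethyl (5R)-5-{[(S)-tert-butylsulfinyl]amino}-5-(2,4,6-trimethoxyphenyl)pentanoate
Product: 13 (6R)-6-(2,4,6-trimethoxyphenyl)piperidin-2-one, via amino ester hydrochloride 12 (not isolated)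
Conditions: HCl (4 M in 1,4-dioxane, 3 equiv), MeOH, 0 °C, 30 min; evaporate; Et3N, MeOH, 60 °C
Reagents that add atoms: none
Why: Acidolysis of the N–S bond (chloride attacks sulfur, faster than benzylic C–N ionisation at 0 °C) followed by 6-exo-trig lactamisation of the freed δ-amino ester; no bond to the stereocentre is broken.

**Step 7**
Reactants: 13 (6R)-6-(2,4,6-trimethoxyphenyl)piperidin-2-one
Product: 14 (6R)-1-methyl-6-(2,4,6-trimethoxyphenyl)piperidin-2-one
Conditions: NaH (1.2 equiv), THF, 0 °C; MeI, 0 °C to rt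
Reagents that add atoms: iodomethane, CI
Why: N-alkylation of the lactam sodium salt by SN2 on MeI; the N–H is the only site NaH deprotonates.

**Step 8**
Reactants: 14 (6R)-1-methyl-6-(2,4,6-trimethoxyphenyl)piperidin-2-one
Product: 15 (2R)-1-methyl-2-(2,4,6-trimethoxyphenyl)piperidine
Conditions: LiAlH4 (2.5 equiv), THF, reflux; H2O, aq. NaOH work-up
Reagents that add atoms: none
Why: Hydride reduction of the tertiary lactam to the amine via the iminium ion; the benzylic stereocentre is not enolisable and is retained.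

**Step 9**
Reactants: 15 (2R)-1-methyl-2-(2,4,6-trimethoxyphenyl)piperidine
Product: 17 1-{2-hydroxy-4,6-dimethoxy-3-[(2R)-1-methylpiperidin-2-yl]phenyl}ethan-1-one, via trimethoxyphenyl methyl ketone 16 (not isolated)
Conditions: Ac2O (5 equiv), BF3·OEt2 (6 equiv), CH2Cl2, 0 °C to rt; then aq. NaOH/MeOH, rt, adjust to pH 8–9
Reagents that add atoms: acetic anhydride, CC(=O)OC(C)=O
Why: Friedel–Crafts acylation at the only type of free ring position, then boron-chelate-assisted cleavage of the ortho-methoxy flanked by both acetyl and piperidinyl (the most twisted ether), by analogy with 4-(2,4,6-trimethoxyphenyl)piperidines; nitrogen is held as its BF3 adduct, which disfavours benzylic C–N ionisation.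

**Step 10**
Reactants: 17 1-{2-hydroxy-4,6-dimethoxy-3-[(2R)-1-methylpiperidin-2-yl]phenyl}ethan-1-one; 18 methyl benzoate
Product: 19 1-{2-hydroxy-4,6-dimethoxy-3-[(2R)-1-methylpiperidin-2-yl]phenyl}-3-phenylpropane-1,3-dione
Conditions: NaH (5 equiv), DMF, 0 °C; 18 (1.5 equiv), 0 °C to rt; AcOH quench
Reagents that add atoms: none
Why: Crossed Claisen condensation; the phenoxide/ketone-enolate dianion attacks the non-enolisable ester and the equilibrium is pulled by deprotonation of the 1,3-diketone.

**Step 11**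
Reactants: 19 1-{2-hydroxy-4,6-dimethoxy-3-[(2R)-1-methylpiperidin-2-yl]phenyl}-3-phenylpropane-1,3-dione
Product: 20 5,7-dimethoxy-8-[(2R)-1-methylpiperidin-2-yl]-2-phenyl-4H-chromen-4-one
Conditions: HCl (g), CHCl3, rt, 2 h; then aq. Na2CO3
Reagents that add atoms: none
Why: Acid-catalysed cyclodehydration (phenol adds to the benzoyl carbonyl, water is lost) closes ring C; only one free ortho-hydroxyl exists, which fixes the piperidine at C8.

**Step 12**
Reactants: 20 5,7-dimethoxy-8-[(2R)-1-methylpiperidin-2-yl]-2-phenyl-4H-chromen-4-one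
Product: 21 5,7-dihydroxy-8-[(2R)-1-methylpiperidin-2-yl]-2-phenyl-4H-chromen-4-one
Conditions: BBr3 (6 equiv), CH2Cl2, −78 °C to rt; ice-water, then aq. NaHCO3 to pH 8
Reagents that add atoms: none
Why: Lewis-acid aryl methyl ether cleavage (bromide removes each methyl by SN2 from the boron-complexed ether); the chelated 5-OMe goes first and the 7-OMe follows at rt, with nitrogen masked as its boron adduct.

**Compound list**
1 | 2,4,6-trimethoxybenzaldehyde | COc1cc(OC)c(C=O)c(OC)c1 | starting material
2 | (S)-2-methylpropane-2-sulfinamide | CC(C)(C)[S@](=O)N | starting material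
3 | (S)-N-[(E)-(2,4,6-trimethoxyphenyl)methylidene]-2-methylpropane-2-sulfinamide | CC(C)(C)[S@](=O)/N=C/c1c(OC)cc(OC)cc1OC | intermediate
4 | methyl acetate | COC(C)=O | starting material
5 | lithium enolate of methyl acetate | [Li]OC(=C)OC | intermediate
6 | triisopropoxytitanium enolate of methyl acetate | C=C(OC)O[Ti](OC(C)C)(OC(C)C)OC(C)C | intermediate
7 | methyl (3R)-3-{[(S)-tert-butylsulfinyl]amino}-3-(2,4,6-trimethoxyphenyl)propanoate | COC(=O)C[C@@H](N[S@@](=O)C(C)(C)C)c1c(OC)cc(OC)cc1OC | intermediate
8 | (3R)-3-{[(S)-tert-butylsulfinyl]amino}-3-(2,4,6-trimethoxyphenyl)propanal | O=CC[C@@H](N[S@@](=O)C(C)(C)C)c1c(OC)cc(OC)cc1OC | intermediate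
9 | ethyl 2-(triphenyl-λ5-phosphanylidene)acetate | CCOC(=O)C=P(c1ccccc1)(c1ccccc1)c1ccccc1 | starting material
10 | ethyl (2E,5R)-5-{[(S)-tert-butylsulfinyl]amino}-5-(2,4,6-trimethoxyphenyl)pent-2-enoate | CCOC(=O)/C=C/C[C@@H](N[S@@](=O)C(C)(C)C)c1c(OC)cc(OC)cc1OC | intermediate
11 | ethyl (5R)-5-{[(S)-tert-butylsulfinyl]amino}-5-(2,4,6-trimethoxyphenyl)pentanoate | CCOC(=O)CCC[C@@H](N[S@@](=O)C(C)(C)C)c1c(OC)cc(OC)cc1OC | intermediate
12 | ethyl (5R)-5-amino-5-(2,4,6-trimethoxyphenyl)pentanoate hydrochloride | CCOC(=O)CCC[C@@H](N)c1c(OC)cc(OC)cc1OC.Cl | intermediate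
13 | (6R)-6-(2,4,6-trimethoxyphenyl)piperidin-2-one | O=C1CCC[C@@H](N1)c1c(OC)cc(OC)cc1OC | intermediate
14 | (6R)-1-methyl-6-(2,4,6-trimethoxyphenyl)piperidin-2-one | CN1C(=O)CCC[C@@H]1c1c(OC)cc(OC)cc1OC | intermediate
15 | (2R)-1-methyl-2-(2,4,6-trimethoxyphenyl)piperidine | CN1CCCC[C@@H]1c1c(OC)cc(OC)cc1OC | intermediate
16 | 1-{2,4,6-trimethoxy-3-[(2R)-1-methylpiperidin-2-yl]phenyl}ethan-1-one | CN1CCCC[C@@H]1c1c(OC)cc(OC)c(C(C)=O)c1OC | intermediate
17 | 1-{2-hydroxy-4,6-dimethoxy-3-[(2R)-1-methylpiperidin-2-yl]phenyl}ethan-1-one | CN1CCCC[C@@H]1c1c(OC)cc(OC)c(C(C)=O)c1O | intermediate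
18 | methyl benzoate | COC(=O)c1ccccc1 | starting material
19 | 1-{2-hydroxy-4,6-dimethoxy-3-[(2R)-1-methylpiperidin-2-yl]phenyl}-3-phenylpropane-1,3-dione | CN1CCCC[C@@H]1c1c(OC)cc(OC)c(C(=O)CC(=O)c2ccccc2)c1O | intermediate
20 | 5,7-dimethoxy-8-[(2R)-1-methylpiperidin-2-yl]-2-phenyl-4H-chromen-4-one | CN1CCCC[C@@H]1c1c(OC)cc(OC)c2c(=O)cc(-c3ccccc3)oc12 | intermediate
21 | 5,7-dihydroxy-8-[(2R)-1-methylpiperidin-2-yl]-2-phenyl-4H-chromen-4-one | CN1CCCC[C@@H]1c1c(O)cc(O)c2c(=O)cc(-c3ccccc3)oc12 | target

**Totals**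
Total step count: 12. Longest linear sequence: 12 steps (1 to 21).

**Three steps most likely to fail**

Step 2 (Mannich addition). The imine is hindered and electron-poor in reactivity terms, so conversion may be slow, and the two ortho-methoxy groups could erode the facial selectivity. The fallback sets out from 3 and comes back at 15. Imine 3 is treated in CH2Cl2 at −48 °C with 4-chlorobutylmagnesium bromide F1 (made from 1-bromo-4-chlorobutane and Mg in THF). The chelated chair addition gives (S)-N-[(1R)-5-chloro-1-(2,4,6-trimethoxyphenyl)pentyl]-2-methylpropane-2-sulfinamide F2 with the same sense of induction. NaH in THF/DMF closes the ring by intramolecular N-alkylation to (2R)-1-[(S)-tert-butylsulfinyl]-2-(2,4,6-trimethoxyphenyl)piperidine F3. HCl/MeOH at 0 °C removes the sulfinyl group to give (2R)-2-(2,4,6-trimethoxyphenyl)piperidine F4, and aqueous CH2O with NaBH(OAc)3 methylates it to 15. If the induction proves reversed in either route, the (R)-sulfinamide is used instead; the configuration is checked by chiral HPLC at 15.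

Step 9 (acetylation/demethylation). The Lewis-acidic medium could ionise the benzylic C–N bond of the very electron-rich arene, or give mixtures of demethylation products. The fallback sets out from 15 and comes back at 16, which is then isolated. Amine 15, protonated with one equivalent of CF3CO2H, is brominated with N-bromosuccinimide in MeCN at 0 °C to give (2R)-2-(3-bromo-2,4,6-trimethoxyphenyl)-1-methylpiperidine F5. Bromine–lithium exchange with n-BuLi in THF at −78 °C gives {2,4,6-trimethoxy-3-[(2R)-1-methylpiperidin-2-yl]phenyl}lithium F6, which is acylated with N-methoxy-N-methylacetamide to ketone 16 without any acid. A short treatment of 16 with BCl3 in CH2Cl2 (−78 to 0 °C) cleaves the flanked ortho-methoxy through the ketone chelate to give 17. The regiochemistry is confirmed by the chelated OH signal and an NOE between the remaining ortho-OMe and the aryl H.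

Step 12 (global demethylation). The 7-OMe may cleave incompletely, or prolonged exposure to BBr3/HBr may erode the stereocentre. The fallback sets out from 20 and comes back at 21. BCl3 in CH2Cl2 (−78 to 0 °C) removes only the carbonyl-chelated 5-methyl to give 5-hydroxy-7-methoxy-8-[(2R)-1-methylpiperidin-2-yl]-2-phenyl-4H-chromen-4-one F7. NaSEt in DMF at 110 °C then removes the 7-methyl by SN2 attack at carbon under non-acidic conditions, and neutralisation gives 21.

**Further compounds**
F1 | step 2 | 4-chlorobutylmagnesium bromide | ClCCCC[Mg]Br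
F2 | step 2 | (S)-N-[(1R)-5-chloro-1-(2,4,6-trimethoxyphenyl)pentyl]-2-methylpropane-2-sulfinamide | ClCCCC[C@@H](N[S@@](=O)C(C)(C)C)c1c(OC)cc(OC)cc1OC
F3 | step 2 | (2R)-1-[(S)-tert-butylsulfinyl]-2-(2,4,6-trimethoxyphenyl)piperidine | CC(C)(C)[S@](=O)N1CCCC[C@@H]1c1c(OC)cc(OC)cc1OC
F4 | step 2 | (2R)-2-(2,4,6-trimethoxyphenyl)piperidine | N1CCCC[C@@H]1c1c(OC)cc(OC)cc1OC
F5 | step 9 | (2R)-2-(3-bromo-2,4,6-trimethoxyphenyl)-1-methylpiperidine | CN1CCCC[C@@H]1c1c(OC)cc(OC)c(Br)c1OC
F6 | step 9 | {2,4,6-trimethoxy-3-[(2R)-1-methylpiperidin-2-yl]phenyl}lithium | CN1CCCC[C@@H]1c1c(OC)cc(OC)c([Li])c1OC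
F7 | step 12 | 5-hydroxy-7-methoxy-8-[(2R)-1-methylpiperidin-2-yl]-2-phenyl-4H-chromen-4-one | CN1CCCC[C@@H]1c1c(OC)cc(O)c2c(=O)cc(-c3ccccc3)oc12
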